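**Retrosynthetic overview**
1. Target 12 ⇒ seco-diphenol 11. The last step is an intramolecular dehydrogenative phenol coupling between C5 of the guaiacyl ring (ring A) and the phenol oxygen of the p-coumaroyl unit. This is the diaryl ether bond the plant presumably closes last, and it forms the only new ring (21-membered).
2. 11 ⇒ anti-aldol adduct 10 (one LiBH4 step: auxiliary off, C9 becomes CH2OH, both aryl acetates off).
3. 10 ⇒ aryloxyacetyl imide 7 + vanillin acetate 8. One auxiliary-controlled anti-glycolate aldol makes the C7–C8 bond and both stereocentres.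
4. 7 ⇒ serotonin hydrochloride 1, chloroacetyl oxazolidinone 3 and 4-acetoxycinnamic acid 5 (N-Boc protection, O-alkylation, N-acylation).
5. Ring order: all aromatic rings are bought; the macrocycle is formed last.

Assumption: the presumed biosynthesis is phenoxyl-radical coupling of N-(p-coumaroyl)serotonin with coniferyl alcohol (C8–O-indolyl coupling, water addition to the quinone methide, then 4-O-5 diaryl ether closure). The target is the erythro (7R,8S) isomer.

**Step 1**
Reactants: 1 serotonin hydrochloride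
Product: 2 N-Boc-serotonin
Conditions: Boc2O (1.05 equiv), NaHCO3 (2.2 equiv), dioxane–H2O 1:1, 0 °C to rt
Reagents that add atoms: di-tert-butyl dicarbonate (Boc2O), CC(C)(C)OC(=O)OC(=O)OC(C)(C)C
Why: Carbamate formation (Boc protection); the amine freed by bicarbonate is far more nucleophilic than the phenol or the indole N–H, so only nitrogen is acylated, and no stereocentre is involved.

**Step 2**
Reactants: 2 N-Boc-serotonin; 3 (S)-4-benzyl-3-(chloroacetyl)oxazolidin-2-one
Product: 4 N-Boc indol-5-yloxyacetyl imide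
Conditions: K2CO3 (1.5 equiv), MeCN, 45 °C
Reagents that add atoms: none
Why: Williamson ether synthesis; the phenoxide, the only group K2CO3 deprotonates, displaces chloride from the activated α-chloro imide by SN2, and the auxiliary stereocentre is untouched.

**Step 3**
Reactants: 4 N-Boc indol-5-yloxyacetyl imide; 5 (E)-4-acetoxycinnamic acid
Product: 7 N-(4-acetoxycinnamoyl) indol-5-yloxyacetyl imide, via ammonium trifluoroacetate 6 (not isolated)
Conditions: TFA–CH2Cl2 1:4, 0 °C, 1 h, evaporate; then 5 (1.1 equiv), EDC (1.2 equiv), HOBt (1.2 equiv), i-Pr2NEt (3 equiv), DMF, 0 °C to rt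
Reagents that add atoms: trifluoroacetic acid, OC(=O)C(F)(F)F (stays only in 6 as the counter-ion)
Why: Acidolytic Boc cleavage followed by carbodiimide/HOBt amide coupling; the liberated amine is acylated by the benzotriazolyl ester much faster than it can attack the imide or the aryl acetate, and no stereocentre is touched.

**Step 4**
Reactants: 7 N-(4-acetoxycinnamoyl) indol-5-yloxyacetyl imide; 8 vanillin acetate
Product: 10 (2R,3R) anti-aldol adduct, via O-TMS aldol ether 9 (not isolated)
Conditions: 8 (1.3 equiv), MgCl2 (0.3 equiv), Et3N (2.5 equiv), TMSCl (2 equiv), EtOAc, rt, 24 h; then MeOH, TFA (cat.), rt, 30 min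
Reagents that add atoms: chlorotrimethylsilane, C[Si](C)(C)Cl (silicon stays only in 9)
Why: Evans magnesium-halide-catalysed direct anti-aldol addition; the chelated Z-magnesium enolate of the (S)-benzyl imide adds to the non-enolisable aldehyde on the face away from the benzyl group through a boat-type transition state and is trapped as the silyl ether, which sets both stereocentres at once as (2R,3R), the erythro pair that becomes C8 and C7 of the target.

**Step 5**
Reactants: 10 (2R,3R) anti-aldol adduct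
Product: 11 (7R,8S) seco-diphenol
Conditions: LiBH4 (6 equiv), H2O (2 equiv), THF, 0 °C to rt; pH 7 buffer work-up
Reagents that add atoms: none
Why: Borohydride reductive cleavage of an N-acyloxazolidinone; LiBH4 reduces the activated imide carbonyl to the primary alcohol and cleaves both aryl acetates in the same pot while the secondary cinnamamide and the indole are inert, so C2 becomes C8 with unchanged geometry (R becomes S only through the priority change) and C7 stays R.

**Step 6**
Reactants: 11 (7R,8S) seco-diphenol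
Product: 12 CNP0276372.1
Conditions: Ag2O (2.5 equiv), dry acetone, 11 added over 6 h to 1 mM final concentration, rt, dark
Reagents that add atoms: none
Why: Proposed new method: Ag2O removes one hydrogen atom from each phenol; the guaiacyl phenoxyl radical is blocked at its para position by the sp3 side chain and at one ortho position by OMe, so its only open carbon is C5, which combines with the oxygen of the tethered p-coumaroyl phenoxyl radical, and the resulting 6-aryloxycyclohexadienone tautomerises to the diaryl ether, closing the 21-membered ring without touching C7 or C8; the closest known reaction type is the one-electron dehydrogenative phenol coupling that gives 4-O-5 diaryl ethers in lignin and hydroxycinnamate dehydrodimers, and oxidative diaryl ether macrocyclisation of the isodityrosine kind.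

**Compound list**
1 | serotonin hydrochloride (5-hydroxytryptamine hydrochloride) | NCCc1c[nH]c2ccc(O)cc12.Cl | starting material
2 | tert-butyl N-[2-(5-hydroxy-1H-indol-3-yl)ethyl]carbamate (N-Boc-serotonin) | CC(C)(C)OC(=O)NCCc1c[nH]c2ccc(O)cc12 | intermediate
3 | (4S)-4-benzyl-3-(2-chloroacetyl)-1,3-oxazolidin-2-one | O=C1OC[C@H](Cc2ccccc2)N1C(=O)CCl | starting material
4 | tert-butyl N-[2-(5-{2-[(4S)-4-benzyl-2-oxo-1,3-oxazolidin-3-yl]-2-oxoethoxy}-1H-indol-3-yl)ethyl]carbamate | O=C1OC[C@H](Cc2ccccc2)N1C(=O)COc1ccc2[nH]cc(CCNC(=O)OC(C)(C)C)c2c1 | intermediate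
5 | (E)-3-(4-acetoxyphenyl)prop-2-enoic acid (4-acetoxycinnamic acid) | CC(=O)Oc1ccc(/C=C/C(=O)O)cc1 | starting material
6 | 2-(5-{2-[(4S)-4-benzyl-2-oxo-1,3-oxazolidin-3-yl]-2-oxoethoxy}-1H-indol-3-yl)ethanaminium trifluoroacetate | O=C1OC[C@H](Cc2ccccc2)N1C(=O)COc1ccc2[nH]cc(CC[NH3+])c2c1.[O-]C(=O)C(F)(F)F | intermediate
7 | 4-[(E)-3-{[2-(5-{2-[(4S)-4-benzyl-2-oxo-1,3-oxazolidin-3-yl]-2-oxoethoxy}-1H-indol-3-yl)ethyl]amino}-3-oxoprop-1-enyl]phenyl acetate | O=C1OC[C@H](Cc2ccccc2)N1C(=O)COc1ccc2[nH]cc(CCNC(=O)/C=C/c3ccc(OC(C)=O)cc3)c2c1 | intermediate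
8 | 4-formyl-2-methoxyphenyl acetate (vanillin acetate) | CC(=O)Oc1ccc(C=O)cc1OC | starting material
9 | trimethylsilyl ether of 10 at the benzylic oxygen, (2R,3R), (4S)-auxiliary | O=C1OC[C@H](Cc2ccccc2)N1C(=O)[C@H](Oc1ccc2[nH]cc(CCNC(=O)/C=C/c3ccc(OC(C)=O)cc3)c2c1)[C@H](O[Si](C)(C)C)c1ccc(OC(C)=O)c(OC)c1 | intermediate
10 | (4S)-3-[(2R,3R)-3-(4-acetoxy-3-methoxyphenyl)-3-hydroxy-2-({3-[2-((E)-4-acetoxycinnamoylamino)ethyl]-1H-indol-5-yl}oxy)propanoyl]-4-benzyl-1,3-oxazolidin-2-one | O=C1OC[C@H](Cc2ccccc2)N1C(=O)[C@H](Oc1ccc2[nH]cc(CCNC(=O)/C=C/c3ccc(OC(C)=O)cc3)c2c1)[C@H](O)c1ccc(OC(C)=O)c(OC)c1 | intermediate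
11 | (E)-N-[2-(5-{[(1R,2S)-1,3-dihydroxy-1-(4-hydroxy-3-methoxyphenyl)propan-2-yl]oxy}-1H-indol-3-yl)ethyl]-3-(4-hydroxyphenyl)prop-2-enamide | OC[C@H](Oc1ccc2[nH]cc(CCNC(=O)/C=C/c3ccc(O)cc3)c2c1)[C@H](O)c1ccc(O)c(OC)c1 | intermediate
12 | CNP0276372.1, the (7R,8S) 21-membered macrocycle formed from 11 by an ether bond between ring A C5 and the p-coumaroyl oxygen | COc1cc2cc(c1O)Oc1ccc(cc1)/C=C/C(=O)NCCc1c[nH]c3ccc(cc13)O[C@@H](CO)[C@@H]2O | target

**Totals**
Total step count: 6. Longest linear sequence: 6 steps (1 → 2 → 4 → 7 → 10 → 11 → 12).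

**Three steps most likely to fail**

Step 6 (oxidative macrocyclisation). The coumaroyl radical can also couple through C8′ (to ring A C5 or O4) or C3′, and ring A can couple through its oxygen to C3′ to give the isomeric ether. Oligomers and side-chain oxidation are also possible. The fallback makes the same C–O bond by copper-catalysed Ullmann etherification and sets out from 7. 5-Iodovanillin is acetylated (Ac2O, pyridine) to 4-acetoxy-3-iodo-5-methoxybenzaldehyde F1. F1 replaces 8 under the step 4 conditions and gives, through the O-TMS iodo aldol ether F2, the iodo anti-aldol adduct F3. LiBH4 as in step 5 gives the iodo seco-diphenol F4. CuI (0.2 equiv), N,N-dimethylglycine, Cs2CO3, dioxane, 90 °C at 2 mM then closes the ring, and the fallback comes back to the route at 12.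

Step 4 (anti-aldol). The α-aryloxy donor may give poor anti/syn selectivity or low conversion in the presence of the amide and indole donors. The fallback builds the stereodiad by a boron syn-aldol in the enantiomeric auxiliary series followed by inversion at the benzylic carbon, and sets out from 2. Alkylation with (R)-4-benzyl-3-(chloroacetyl)oxazolidin-2-one (K2CO3, MeCN) gives the (R)-auxiliary N-Boc imide F5. TFA, then 5 with EDC/HOBt, gives through the (R)-auxiliary ammonium trifluoroacetate F6 the (R)-auxiliary cinnamamide imide F7. Bu2BOTf (2.5 equiv), i-Pr2NEt, CH2Cl2, −78 to 0 °C, then 8 and oxidative work-up, gives the (2R,3S) syn-aldol adduct F8. Mitsunobu reaction (4-nitrobenzoic acid, PPh3, DIAD, THF, 0 °C) inverts C3 to the (2R,3R) 4-nitrobenzoate F9. LiBH4 in THF cleaves the auxiliary, the nitrobenzoate and both acetates, and the fallback comes back to the route at 11.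

Step 5 (LiBH4 cleavage). Once the para-phenoxide is unmasked, retro-aldol cleavage or epimerisation at C8 can compete with imide reduction. The fallback hydrolyses first and reduces the acid, and sets out from 10. LiOH/H2O2 in THF–H2O at 0 °C removes the auxiliary and both acetates to give the (2R,3R)-dihydroxy acid F10. BH3·THF at 0 °C reduces the carboxylic acid in preference to the cinnamamide, and the fallback comes back to the route at 11.

**Further compounds**
F1 | step 6 | 4-acetoxy-3-iodo-5-methoxybenzaldehyde | CC(=O)Oc1c(I)cc(C=O)cc1OC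
F2 | step 6 | O-TMS iodo aldol ether, (2R,3R), (4S)-auxiliary | O=C1OC[C@H](Cc2ccccc2)N1C(=O)[C@H](Oc1ccc2[nH]cc(CCNC(=O)/C=C/c3ccc(OC(C)=O)cc3)c2c1)[C@H](O[Si](C)(C)C)c1cc(I)c(OC(C)=O)c(OC)c1
F3 | step 6 | iodo anti-aldol adduct, (2R,3R), (4S)-auxiliary | O=C1OC[C@H](Cc2ccccc2)N1C(=O)[C@H](Oc1ccc2[nH]cc(CCNC(=O)/C=C/c3ccc(OC(C)=O)cc3)c2c1)[C@H](O)c1cc(I)c(OC(C)=O)c(OC)c1
F4 | step 6 | iodo seco-diphenol, (1R,2S)-diol with 4-hydroxy-3-iodo-5-methoxyphenyl ring | OC[C@H](Oc1ccc2[nH]cc(CCNC(=O)/C=C/c3ccc(O)cc3)c2c1)[C@H](O)c1cc(I)c(O)c(OC)c1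
F5 | step 4 | (R)-auxiliary N-Boc indol-5-yloxyacetyl imide | O=C1OC[C@@H](Cc2ccccc2)N1C(=O)COc1ccc2[nH]cc(CCNC(=O)OC(C)(C)C)c2c1
F6 | step 4 | (R)-auxiliary ammonium trifluoroacetate | O=C1OC[C@@H](Cc2ccccc2)N1C(=O)COc1ccc2[nH]cc(CC[NH3+])c2c1.[O-]C(=O)C(F)(F)F
F7 | step 4 | (R)-auxiliary N-(4-acetoxycinnamoyl) indol-5-yloxyacetyl imide | O=C1OC[C@@H](Cc2ccccc2)N1C(=O)COc1ccc2[nH]cc(CCNC(=O)/C=C/c3ccc(OC(C)=O)cc3)c2c1
F8 | step 4 | (2R,3S) syn-aldol adduct, (4R)-auxiliary | O=C1OC[C@@H](Cc2ccccc2)N1C(=O)[C@H](Oc1ccc2[nH]cc(CCNC(=O)/C=C/c3ccc(OC(C)=O)cc3)c2c1)[C@@H](O)c1ccc(OC(C)=O)c(OC)c1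
F9 | step 4 | (2R,3R) 4-nitrobenzoate, (4R)-auxiliary | O=C1OC[C@@H](Cc2ccccc2)N1C(=O)[C@H](Oc1ccc2[nH]cc(CCNC(=O)/C=C/c3ccc(OC(C)=O)cc3)c2c1)[C@H](OC(=O)c1ccc(cc1)[N+](=O)[O-])c1ccc(OC(C)=O)c(OC)c1
F10 | step 5 | (2R,3R)-3-hydroxy-3-(4-hydroxy-3-methoxyphenyl)-2-({3-[2-((E)-4-hydroxycinnamoylamino)ethyl]-1H-indol-5-yl}oxy)propanoic acid | OC(=O)[C@H](Oc1ccc2[nH]cc(CCNC(=O)/C=C/c3ccc(O)cc3)c2c1)[C@H](O)c1ccc(O)c(OC)c1
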